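**Plan**

- Retrosynthesis of the pyran: cut C2=CH2 (methylenation of a δ-lactone), then O1–C6 and C5–Br (bromolactonisation of an α-hydroxy acid), then C4–C5 (prenyl unit by epoxide opening) and C3–O (asymmetric epoxidation of a 2-substituted allyl alcohol grown from an allyl group).
- Retrosynthesis of the cyclohexane (C1' on the pyran, C3' = CHBr, C4' = C(Cl)CH3): the Br/Cl pair is swapped back to a diaxial tertiary bromide/secondary chloride, then cut at C4'–Br, C4'–CH3 and C3'–Cl to (4R)-4-allylcyclohex-2-enone. C3' is then taken out of the ring, so the enone comes from a cyclopentanone silyl enol ether plus one CH2.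
- Enabling feature: C1' is γ to C4' in the six-membered ring but β to the carbonyl in the five-membered ring (atoms C4', C2', C1', C6', C5'). There a catalytic conjugate reduction sets C1' and at the same time fixes the enol ether C4'=C2', the bond into which C3' is inserted.
- Forward order: five-membered carbocycle, ring expansion to the six-membered ring (step 4), ring halogens, side chain, tertiary carbinol, pyranone ring, exocyclic enol ether last.
- Stereochemistry: C1' from the CuH/(S)-p-Tol-BINAP reduction; C3' and C4' relayed from C1' through the chair (axial chlorination, axial bromide capture, suprafacial 1,2-interchange); pyran C3 from Sharpless epoxidation (L-(+)-tartrate, reagent control); C5 from C3 in the chair bromolactonisation.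

Key step: step 4

Assumption: the sense of induction of the CuH/p-Tol-BINAP reduction is taken as (S)-ligand giving (R)-C3 of 6; if it is the opposite, the (R)-ligand is used.

**Step 1**
Reactants: 1 3-ethoxycyclopent-2-en-1-one; 2 prop-2-en-1-ylmagnesium bromide
Product: 3 3-(prop-2-en-1-yl)cyclopent-2-en-1-one
Conditions: THF, 0 °C; then 1 M HCl, 0 °C to rt
Reagents that add atoms: none
Why: Stork–Danheiser sequence, in which 1,2-addition of the Grignard reagent to the vinylogous ester and acid-promoted loss of ethanol transpose the carbonyl and should give the 3-substituted enone; no stereocentre is formed.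

**Step 2**
Reactants: 3 3-(prop-2-en-1-yl)cyclopent-2-en-1-one
Product: 6 trimethyl{[(3R)-3-(prop-2-en-1-yl)cyclopent-1-en-1-yl]oxy}silane, via bis(enoxy)diphenylsilane 4 (not isolated), via lithium enolate 5 (not isolated)
Conditions: CuCl (5 mol%), NaOt-Bu (5 mol%), (S)-p-Tol-BINAP (5 mol%), Ph2SiH2 (0.55 equiv), toluene, 0 °C; then MeLi (1.1 equiv), THF, −78 to 0 °C; then Me3SiCl, −78 °C to rt
Reagents that add atoms: chlorotrimethylsilane, C[Si](C)(C)Cl
Why: Copper hydride asymmetric conjugate reduction delivers hydride to C3 from one enantiotopic face, so the ligand sets the C3 stereocentre and the silicon enolate is formed only towards C2; silicon-to-lithium exchange with MeLi and silylation keep this regiochemistry.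

**Step 3**
Reactants: 6 trimethyl{[(3R)-3-(prop-2-en-1-yl)cyclopent-1-en-1-yl]oxy}silane
Product: 7 trimethyl{[(1S,4R,5R)-4-(prop-2-en-1-yl)bicyclo[3.1.0]hexan-1-yl]oxy}silane
Conditions: Et2Zn (1.2 equiv), CH2I2 (1.2 equiv), CH2Cl2, 0 °C
Reagents that add atoms: diiodomethane, ICI
Why: Simmons–Smith cyclopropanation, in which the electrophilic zinc carbenoid should add to the electron-rich enol ether far faster than to the terminal alkene and anti to the neighbouring allyl group; this sets C1 and C5 (cis fusion enforced), both of which are erased in step 4.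

**Step 4**
Reactants: 7 trimethyl{[(1S,4R,5R)-4-(prop-2-en-1-yl)bicyclo[3.1.0]hexan-1-yl]oxy}silane
Product: 9 (4R)-4-(prop-2-en-1-yl)cyclohex-2-en-1-one, via 3-chloro ketone 8 (not isolated)
Conditions: FeCl3 (2.2 equiv), DMF, 0 °C to rt; then NaOAc, MeOH, reflux
Reagents that add atoms: none
Why: FeCl3 oxidises the siloxycyclopropane by single-electron transfer to a cyclopropyloxy radical, which undergoes β-scission of the C1–C5 bond shared by the three- and five-membered rings to give a C3 radical of a cyclohexanone; chlorine-atom transfer from a second FeCl3 gives 3-chloro ketone 8, and NaOAc then eliminates HCl (E1cB) to the enone. The closest known reaction type is the Saegusa–Ito one-carbon ring expansion of cycloalkanone silyl enol ethers. No ring is closed: the cyclopropane is opened and its CH2 becomes C2 of the new six-membered ring, between the carbonyl carbon and the former enol carbon. The only new stereocentre, C3 of 8 (chlorine transfer anti to the neighbouring allyl group), is removed again by the elimination, while the existing stereocentre is not part of the reacting bonds and becomes C4 of the enone unchanged. The step needs cleavage of the ring-fusion bond and not of the C1–C6 bond (which would give a 2-methylcyclopentanone); fusion-bond cleavage gives the secondary ring radical and the strain-free cyclohexanone and is the established course for 1-siloxybicyclo[n.1.0]alkanes. The terminal alkene should survive because the C3 radical could close onto it only in disfavoured 4-exo or 5-endo modes.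

**Step 5**
Reactants: 9 (4R)-4-(prop-2-en-1-yl)cyclohex-2-en-1-one
Product: 11 (2R,4R)-2-chloro-4-(prop-2-en-1-yl)cyclohexan-1-one, via lithium enolate 10 (not isolated)
Conditions: LiBH(s-Bu)3 (1.05 equiv), THF, −78 °C; then N-chlorosuccinimide, THF, −78 °C; pH 7 buffer
Reagents that add atoms: N-chlorosuccinimide, O=C1CCC(=O)N1Cl
Why: Conjugate reduction of the β-unsubstituted cyclohexenone gives the C1–C2 enolate regiospecifically, and kinetic enolate α-chlorination should occur by axial attack through a chair with the allyl group equatorial, placing chlorine axial and trans to the allyl group.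

**Step 6**
Reactants: 11 (2R,4R)-2-chloro-4-(prop-2-en-1-yl)cyclohexan-1-one
Product: 12 (1S,2R,4R)-2-chloro-1-methyl-4-(prop-2-en-1-yl)cyclohexan-1-ol
Conditions: MeMgBr (1.2 equiv), Et2O/THF, −78 °C; then pH 7 phosphate buffer at −78 °C
Reagents that add atoms: methylmagnesium bromide, C[Mg]Br
Why: Grignard 1,2-addition to the α-chloro ketone at low temperature, where attack anti to the axial C–Cl bond should give mainly the cis-chlorohydrin; the configuration of this carbinol centre does not matter because it is ionised in step 7.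

**Step 7**
Reactants: 12 (1S,2R,4R)-2-chloro-1-methyl-4-(prop-2-en-1-yl)cyclohexan-1-ol
Product: 14 (1S,2S,4R)-2-bromo-1-chloro-1-methyl-4-(prop-2-en-1-yl)cyclohexane, via diaxial bromochloride 13 (not isolated)
Conditions: Me3SiBr (1.5 equiv), CH2Cl2, −20 to 0 °C; then solvent exchange to chlorobenzene, 110 °C
Reagents that add atoms: bromotrimethylsilane, C[Si](C)(C)Br
Why: SN1 bromination of the tertiary alcohol, in which the cation is bridged by the axial chlorine and captured by bromide on the opposite axial face to give trans-diaxial 13; heating should then effect the thermal diaxial-to-diequatorial 1,2-interchange of vicinal halides (both halogens migrate suprafacially, each carbon is inverted), putting chlorine on the tertiary and bromine on the secondary carbon, both equatorial.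

**Step 8**
Reactants: 14 (1S,2S,4R)-2-bromo-1-chloro-1-methyl-4-(prop-2-en-1-yl)cyclohexane
Product: 15 2-[(1R,3S,4S)-3-bromo-4-chloro-4-methylcyclohexyl]acetaldehyde
Conditions: O3, CH2Cl2/MeOH, −78 °C; then Me2S, −78 °C to rt
Reagents that add atoms: ozone, [O-][O+]=O
Why: Ozonolysis with reductive work-up cleaves the only alkene; the halogenated ring is inert and no stereocentre is touched.

**Step 9**
Reactants: 15 2-[(1R,3S,4S)-3-bromo-4-chloro-4-methylcyclohexyl]acetaldehyde
Product: 16 2-[(1S,3S,4S)-3-bromo-4-chloro-4-methylcyclohexyl]prop-2-enal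
Conditions: 37% aq. CH2O, pyrrolidine (10 mol%), propanoic acid (10 mol%), i-PrOH, 45 °C
Reagents that add atoms: formaldehyde, C=O
Why: Amine-catalysed Mannich condensation and elimination (organocatalytic α-methylenation of an aldehyde) should install the exocyclic methylene without touching the ring stereocentres.

**Step 10**
Reactants: 16 2-[(1S,3S,4S)-3-bromo-4-chloro-4-methylcyclohexyl]prop-2-enal
Product: 17 2-[(1S,3S,4S)-3-bromo-4-chloro-4-methylcyclohexyl]prop-2-en-1-ol
Conditions: NaBH4, CeCl3·7H2O, MeOH, −40 to 0 °C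
Reagents that add atoms: none
Why: Luche reduction should reduce the enal 1,2 to the 2-substituted allylic alcohol; no stereocentre is formed.

**Step 11**
Reactants: 17 2-[(1S,3S,4S)-3-bromo-4-chloro-4-methylcyclohexyl]prop-2-en-1-ol
Product: 18 {(2S)-2-[(1S,3S,4S)-3-bromo-4-chloro-4-methylcyclohexyl]oxiran-2-yl}methanol
Conditions: Ti(Oi-Pr)4 (10 mol%), L-(+)-diisopropyl tartrate (12 mol%), t-BuOOH, 4 Å molecular sieves, CH2Cl2, −20 °C
Reagents that add atoms: tert-butyl hydroperoxide, CC(C)(C)OO
Why: Sharpless asymmetric epoxidation, in which L-(+)-tartrate should deliver oxygen to the face that makes the new quaternary centre (S) (the same face that gives (S)-glycidol from allyl alcohol, the ring taking the place of H), under reagent control and independent of the remote ring stereocentres.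

**Step 12**
Reactants: 18 {(2S)-2-[(1S,3S,4S)-3-bromo-4-chloro-4-methylcyclohexyl]oxiran-2-yl}methanol; 19 (2-methylprop-1-en-1-yl)magnesium bromide
Product: 20 (2S)-2-[(1S,3S,4S)-3-bromo-4-chloro-4-methylcyclohexyl]-5-methylhex-4-ene-1,2-diol
Conditions: 19 (2.5 equiv), CuI (10 mol%), THF, −30 to 0 °C; then aq. NH4Cl
Reagents that add atoms: none
Why: Copper-catalysed SN2 opening of the 2,2-disubstituted epoxide at its CH2 terminus leaves the quaternary carbinol centre untouched (retention) and introduces the prenyl unit; the equatorial ring halides have no anti-periplanar hydrogen for E2.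

**Step 13**
Reactants: 20 (2S)-2-[(1S,3S,4S)-3-bromo-4-chloro-4-methylcyclohexyl]-5-methylhex-4-ene-1,2-diol
Product: 22 (2S)-2-[(1S,3S,4S)-3-bromo-4-chloro-4-methylcyclohexyl]-2-hydroxy-5-methylhex-4-enoic acid, via hydroxy aldehyde 21 (not isolated)
Conditions: Dess–Martin periodinane, CH2Cl2, 0 °C; then NaClO2, NaH2PO4, 2-methylbut-2-ene, t-BuOH/H2O, 0 °C to rt
Reagents that add atoms: sodium chlorite, [Na+].[O-]Cl=O
Why: Dess–Martin oxidation of the primary hydroxyl (the tertiary one cannot be oxidised) followed by Pinnick oxidation should give the α-hydroxy acid without touching the trisubstituted alkene, the hypochlorite being scavenged by 2-methylbut-2-ene.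

**Step 14**
Reactants: 22 (2S)-2-[(1S,3S,4S)-3-bromo-4-chloro-4-methylcyclohexyl]-2-hydroxy-5-methylhex-4-enoic acid
Product: 23 (3S,5R)-5-bromo-3-[(1S,3S,4S)-3-bromo-4-chloro-4-methylcyclohexyl]-3-hydroxy-6,6-dimethyloxan-2-one
Conditions: N-bromosuccinimide, CH2Cl2, −20 to 0 °C, dark
Reagents that add atoms: N-bromosuccinimide, O=C1CCC(=O)N1Br
Why: Bromolactonisation by Markovnikov 6-endo attack of the carboxyl oxygen on the bromonium ion at the tertiary carbon; a chair transition state with the cyclohexyl group equatorial and anti addition should place bromine equatorial and cis to the cyclohexyl group, so C5 is set from C3.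

**Step 15**
Reactants: 23 (3S,5R)-5-bromo-3-[(1S,3S,4S)-3-bromo-4-chloro-4-methylcyclohexyl]-3-hydroxy-6,6-dimethyloxan-2-one
Product: 24 (3S,5R)-5-bromo-3-[(1S,3S,4S)-3-bromo-4-chloro-4-methylcyclohexyl]-6,6-dimethyl-3-[(trimethylsilyl)oxy]oxan-2-one
Conditions: 1-(trimethylsilyl)imidazole, CH2Cl2, rt
Reagents that add atoms: 1-(trimethylsilyl)imidazole, C[Si](C)(C)n1ccnc1
Why: Silylation of the tertiary alcohol keeps the acidic OH away from the titanium reagent of the next step.

**Step 16**
Reactants: 24 (3S,5R)-5-bromo-3-[(1S,3S,4S)-3-bromo-4-chloro-4-methylcyclohexyl]-6,6-dimethyl-3-[(trimethylsilyl)oxy]oxan-2-one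
Product: 26 (3S,5R)-5-bromo-3-[(1S,3S,4S)-3-bromo-4-chloro-4-methylcyclohexyl]-6,6-dimethyl-2-methylideneoxan-3-ol, via silyl ether 25 (not isolated)
Conditions: Cp2TiMe2 (3 equiv), toluene, 65 °C, dark; then K2CO3 (cat.), MeOH, 0 °C to rt
Reagents that add atoms: bis(cyclopentadienyl)dimethyltitanium (Cp2TiMe2), C[Ti](C)(C1C=CC=C1)C1C=CC=C1
Why: Petasis methylenation (Cp2Ti=CH2 from Cp2TiMe2, [2+2] and retro-[2+2]) should convert the lactone carbonyl into the exocyclic enol ether without acid or base, and base-catalysed methanolysis then removes the trimethylsilyl ether under conditions that do not protonate the enol ether.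

**Compound list**

1 | 3-ethoxycyclopent-2-en-1-one | CCOC1=CC(=O)CC1 | starting material
2 | prop-2-en-1-ylmagnesium bromide | C=CC[Mg]Br | starting material
3 | 3-(prop-2-en-1-yl)cyclopent-2-en-1-one | C=CCC1=CC(=O)CC1 | intermediate
4 | bis{[(3R)-3-(prop-2-en-1-yl)cyclopent-1-en-1-yl]oxy}diphenylsilane | C=CC[C@H]1CCC(O[Si](c2ccccc2)(c2ccccc2)OC2=C[C@@H](CC=C)CC2)=C1 | intermediate
5 | lithium (3R)-3-(prop-2-en-1-yl)cyclopent-1-en-1-olate | C=CC[C@H]1CCC([O-])=C1.[Li+] | intermediate
6 | trimethyl{[(3R)-3-(prop-2-en-1-yl)cyclopent-1-en-1-yl]oxy}silane | C=CC[C@H]1CCC(O[Si](C)(C)C)=C1 | intermediate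
7 | trimethyl{[(1S,4R,5R)-4-(prop-2-en-1-yl)bicyclo[3.1.0]hexan-1-yl]oxy}silane | C=CC[C@H]1CC[C@]2(O[Si](C)(C)C)C[C@H]12 | intermediate
8 | (3S,4R)-3-chloro-4-(prop-2-en-1-yl)cyclohexan-1-one (trans; C3 is lost again in the same step) | C=CC[C@H]1CCC(=O)C[C@@H]1Cl | intermediate
9 | (4R)-4-(prop-2-en-1-yl)cyclohex-2-en-1-one | C=CC[C@H]1CCC(=O)C=C1 | intermediate
10 | lithium (4R)-4-(prop-2-en-1-yl)cyclohex-1-en-1-olate | C=CC[C@H]1CCC([O-])=CC1.[Li+] | intermediate
11 | (2R,4R)-2-chloro-4-(prop-2-en-1-yl)cyclohexan-1-one | C=CC[C@H]1CCC(=O)[C@H](Cl)C1 | intermediate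
12 | (1S,2R,4R)-2-chloro-1-methyl-4-(prop-2-en-1-yl)cyclohexan-1-ol | C=CC[C@H]1CC[C@](C)(O)[C@H](Cl)C1 | intermediate
13 | (1R,2R,4R)-1-bromo-2-chloro-1-methyl-4-(prop-2-en-1-yl)cyclohexane | C=CC[C@H]1CC[C@@](C)(Br)[C@H](Cl)C1 | intermediate
14 | (1S,2S,4R)-2-bromo-1-chloro-1-methyl-4-(prop-2-en-1-yl)cyclohexane | C=CC[C@H]1CC[C@](C)(Cl)[C@@H](Br)C1 | intermediate
15 | 2-[(1R,3S,4S)-3-bromo-4-chloro-4-methylcyclohexyl]acetaldehyde | O=CC[C@H]1CC[C@](C)(Cl)[C@@H](Br)C1 | intermediate
16 | 2-[(1S,3S,4S)-3-bromo-4-chloro-4-methylcyclohexyl]prop-2-enal | C=C(C=O)[C@H]1CC[C@](C)(Cl)[C@@H](Br)C1 | intermediate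
17 | 2-[(1S,3S,4S)-3-bromo-4-chloro-4-methylcyclohexyl]prop-2-en-1-ol | C=C(CO)[C@H]1CC[C@](C)(Cl)[C@@H](Br)C1 | intermediate
18 | {(2S)-2-[(1S,3S,4S)-3-bromo-4-chloro-4-methylcyclohexyl]oxiran-2-yl}methanol | OC[C@]1(CO1)[C@H]1CC[C@](C)(Cl)[C@@H](Br)C1 | intermediate
19 | (2-methylprop-1-en-1-yl)magnesium bromide | CC(C)=C[Mg]Br | starting material
20 | (2S)-2-[(1S,3S,4S)-3-bromo-4-chloro-4-methylcyclohexyl]-5-methylhex-4-ene-1,2-diol | CC(C)=CC[C@](CO)(O)[C@H]1CC[C@](C)(Cl)[C@@H](Br)C1 | intermediate
21 | (2S)-2-[(1S,3S,4S)-3-bromo-4-chloro-4-methylcyclohexyl]-2-hydroxy-5-methylhex-4-enal | CC(C)=CC[C@](C=O)(O)[C@H]1CC[C@](C)(Cl)[C@@H](Br)C1 | intermediate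
22 | (2S)-2-[(1S,3S,4S)-3-bromo-4-chloro-4-methylcyclohexyl]-2-hydroxy-5-methylhex-4-enoic acid | CC(C)=CC[C@](C(=O)O)(O)[C@H]1CC[C@](C)(Cl)[C@@H](Br)C1 | intermediate
23 | (3S,5R)-5-bromo-3-[(1S,3S,4S)-3-bromo-4-chloro-4-methylcyclohexyl]-3-hydroxy-6,6-dimethyloxan-2-one | O=C1OC(C)(C)[C@H](Br)C[C@]1(O)[C@H]1CC[C@](C)(Cl)[C@@H](Br)C1 | intermediate
24 | (3S,5R)-5-bromo-3-[(1S,3S,4S)-3-bromo-4-chloro-4-methylcyclohexyl]-6,6-dimethyl-3-[(trimethylsilyl)oxy]oxan-2-one | O=C1OC(C)(C)[C@H](Br)C[C@]1(O[Si](C)(C)C)[C@H]1CC[C@](C)(Cl)[C@@H](Br)C1 | intermediate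
25 | {[(3S,5R)-5-bromo-3-[(1S,3S,4S)-3-bromo-4-chloro-4-methylcyclohexyl]-6,6-dimethyl-2-methylideneoxan-3-yl]oxy}trimethylsilane | C=C1OC(C)(C)[C@H](Br)C[C@]1(O[Si](C)(C)C)[C@H]1CC[C@](C)(Cl)[C@@H](Br)C1 | intermediate
26 | (3S,5R)-5-bromo-3-[(1S,3S,4S)-3-bromo-4-chloro-4-methylcyclohexyl]-6,6-dimethyl-2-methylideneoxan-3-ol | C=C1OC(C)(C)[C@H](Br)C[C@]1(O)[C@H]1CC[C@](C)(Cl)[C@@H](Br)C1 | target

Total step count: 16. Longest linear sequence: 16 steps (1 to 26).

**Steps most likely to fail**

Step 7. The equilibrium between the diaxial and the diequatorial bromochloride may stop short of full conversion, and loss of HBr from the tertiary bromide may compete at the temperature needed. In the fallback the interchange is not forced thermally. The mixture of 13 and 14 obtained after brief warming is treated with AgOSO2CF3 and 2,6-di-tert-butylpyridine in acetone/H2O at 0 °C. This should hydrolyse only the anchimerically assisted tertiary axial bromide of 13, giving (1R,2R,4R)-2-chloro-1-methyl-4-(prop-2-en-1-yl)cyclohexan-1-ol F1, while 14 is left and separated. F1 is returned to Me3SiBr, where it ionises to the same chlorine-bridged cation, and the cycle is repeated. The fallback sets out from 13 and comes back to the route at 14.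

Step 14. The bromonium ion may be opened in the 5-exo sense by the carboxyl group or by the neighbouring tertiary hydroxyl, and the chair preference that sets C5 may be weak. The fallback sets out from 22 and replaces the kinetic bromonium cyclisation by a reversible mercuricyclisation with Hg(O2CCF3)2 in MeNO2 at 0 °C, where thermodynamic control should favour the δ-lactone with equatorial mercury. Exchange with aqueous KBr gives (3S,5R)-5-(bromomercurio)-3-[(1S,3S,4S)-3-bromo-4-chloro-4-methylcyclohexyl]-3-hydroxy-6,6-dimethyloxan-2-one F2. Bromodemercuration with retention (Br2, LiBr, pyridine, O2, 0 °C) then comes back to the route at 23.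

Step 6. The Grignard reagent may enolise the α-chloro ketone (returning epimerised ketone), or the halomagnesium alkoxide may undergo semipinacol shift on warming. The fallback sets out from 11 and uses non-basic Lombardo methylenation (Zn, CH2Br2, TiCl4, THF, 0 °C to rt) to give (2R,4R)-2-chloro-1-methylidene-4-(prop-2-en-1-yl)cyclohexane F3. Markovnikov addition of anhydrous HBr (CH2Cl2, −78 °C) to the 1,1-disubstituted alkene passes through the same chlorine-bridged tertiary cation and comes back to the route at 13, which is then heated as in step 7.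

**Further compounds**

F1 | step 7 | (1R,2R,4R)-2-chloro-1-methyl-4-(prop-2-en-1-yl)cyclohexan-1-ol | C=CC[C@H]1CC[C@@](C)(O)[C@H](Cl)C1
F2 | step 14 | (3S,5R)-5-(bromomercurio)-3-[(1S,3S,4S)-3-bromo-4-chloro-4-methylcyclohexyl]-3-hydroxy-6,6-dimethyloxan-2-one | O=C1OC(C)(C)[C@H]([Hg]Br)C[C@]1(O)[C@H]1CC[C@](C)(Cl)[C@@H](Br)C1
F3 | step 6 | (2R,4R)-2-chloro-1-methylidene-4-(prop-2-en-1-yl)cyclohexane | C=CC[C@H]1CCC(=C)[C@H](Cl)C1
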